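(Readings and results come from a simulation on assumed constants; the scatter is artificial.)

A ratio starts the dispute: the highest target reading of a run over the coupling partner charged, both in percent of the starting material charged.

| flask | starting material | coupling partner | protic impurity | remark | time |
|---|---|---|---|---|---|
| grey | 0.25 M | 0.10 M | 0.0125 M | run made earlier |  |
| violet | 0.25 M | 0.15 M | 0.0125 M | run made earlier |  |
| flask | 0.25 M | 0.200 M | 0.0125 M |  | 2.5 d |

- grey (time / h: target / %, starting material / %): 0.500: 7.0, 85.4; 1.33: 10.9, 73.6; 3.00: 12.3, 65.8; 8.00: 6.0, 56.7; 20.0: 6.4, 54.8; 50.0: 7.0, 56.8
- violet (time / h: target / %, starting material / %): 0.500: 13.5, 81.3; 1.33: 18.0, 66.3; 3.00: 15.9, 51.9; 8.00: 9.9, 43.1; 20.0: 8.7, 38.2; 50.0: 8.9, 36.9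

(each reading ± 1 percentage point)

- a reading of starting material is of its free form alone

1. the best time, 2.5 d at the latest, for target
2. the amount of target, in percent of the starting material charged, at that time

Follow one molecule of coupling partner, charged below the starting material and so the limiting reagent, and ask how likely it is to stand as target at the highest reading. The grey run reads 30.8 % and the violet run 30.0 %. These stand 0.80 percentage points apart, and each target reading carries a scatter of 1 point. So I take their mean, 30.4 %, as the peak share and hold it constant as [coupling partner] rises. At [coupling partner] = 0.200 M, which is 80.0 % of the starting material charged, my reckoning gives the flask a peak of 24.3 %, though it names no time.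

My colleague, who made the forecast, holds a different view: target passes reversibly into a by-product, so its course has to be followed through time. The forecast is 22 % at 0.06 d, lower than my figure, and rests on this: “Stepping target through gives about 16, 21, 22 and 21%.”

    starting material + coupling partner ⇌ target (K = 34.0 M⁻¹, k = 2.50 M⁻¹ h⁻¹)
    starting material + coupling partner ⇌ isomer of the product A (K = 100 M⁻¹, k = 0.200 M⁻¹ h⁻¹)
    target ⇌ isomer of the product B (K = 4.70, k = 0.600 h⁻¹)
    starting material + protic impurity → quenched substrate (k = 49.0 M⁻¹ h⁻¹)

The flask peaks at 22.6 % at 0.0660 d, so the forecast holds, falling 0.60 points short, while my figure stands 1.7 points too high. The peak share of this flask is 28.3 %, not the 30.4 % I carried. My constant share stands on readings at 0.10 M and 0.15 M, and outside them it has to be tried. The neighbour with [coupling partner] = 0.050 M has 20.0 % of the starting material charged as partner, so the constant share reckons 6.07 %. That neighbour gives 6.71 %, so its peak share is 33.5 %, higher than the 30.4 % I carried.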